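## Retrosynthetic overview

- Ring C (the pendant 2-hydroxy-4,6-dioxocyclohexenyl ring) is cut between C-1′ and the enol carbon C-2′ (Dieckmann condensation). Ring B (the dihydropyran) is cut at O-1–C-2 (oxa-Michael addition). Both closures run in one operation on the acyclic β-hydroxy ketone 11.
- 11 comes from an aldol addition of methyl ketone 5 to lactol 9. 9 comes from an enamine-catalysed addition of 3-methylbutanal to alkylidene trione 8, which sets C-3 and C-4. 8 is the Knoevenagel product of syncarpic acid 6, and 6 (ring A) is the Dieckmann product of the same keto ester 5.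
- Enabling feature: C-1′ of ring C is the central carbon of a β-triketone whose other α-carbons (C-3′, C-5′) are quaternary, so the open 3,5-dioxo ester can enolise only at the future C-1′. C-2 of ring B lies β to that triketone and carries O-1, so ring B is the reversible oxa-Michael adduct of the ring A enol onto a ring C alkylidene, and C-2 can settle thermodynamically.
- Ring order: A (step 4), then C and B together (step 8).

Key step: step 8

Remark: β-triketone units are drawn as single enol tautomers; lactol 9 and carbinols 11 and 12 are carried as mixtures at the one centre (the future C-2) that the last step resets.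

## Route

Step 1
Reactants: 1 2,2,4,4-tetramethylcyclobutane-1,3-dione
Product: 2 methyl 2,2,4-trimethyl-3-oxopentanoate
Conditions: NaOMe (5 mol%), MeOH, 23 °C
Reagents that add atoms: methanol, CO
Why: Methoxide adds to a carbonyl of the strained, non-enolisable dione and the adduct opens by retro-Claisen C–C cleavage, the ketone enolate being protonated by methanol so that the base turns over; no stereocentre is formed.

Step 2
Reactants: 2 methyl 2,2,4-trimethyl-3-oxopentanoate; 3 acetaldehyde
Product: 4 methyl 5-hydroxy-2,2,4,4-tetramethyl-3-oxohexanoate (racemic)
Conditions: LiN(iPr)2, THF, −78 → 0 °C; then 3, −78 °C; AcOH, −78 °C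
Reagents that add atoms: none
Why: Aldol addition of the tetrasubstituted lithium enolate formed at the only α-C–H of 2 (the isopropyl methine), chosen over direct acetylation because an aldehyde cannot O-acylate the hindered enolate; the carbinol centre is racemic and is removed in step 3.

Step 3
Reactants: 4 methyl 5-hydroxy-2,2,4,4-tetramethyl-3-oxohexanoate
Product: 5 methyl 2,2,4,4-tetramethyl-3,5-dioxohexanoate
Conditions: Dess–Martin periodinane, CH2Cl2, 0 → 23 °C
Reagents that add atoms: none
Why: Dess–Martin oxidation of the secondary alcohol under near-neutral conditions should avoid retro-aldol cleavage and lactonisation of the α-quaternary β-hydroxy ketone.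

Step 4
Reactants: 5 methyl 2,2,4,4-tetramethyl-3,5-dioxohexanoate
Product: 6 syncarpic acid (5-hydroxy-2,2,6,6-tetramethylcyclohex-4-ene-1,3-dione)
Conditions: KOtBu (2.2 equiv), THF, 0 → 23 °C; then 1 M HCl
Reagents that add atoms: none
Why: Dieckmann condensation in which the methyl ketone, the only enolisable site, attacks the ester (6-exo-trig, helped by the two gem-dimethyl groups) and the closure is driven by formation of the stabilised trione enolate.

Step 5
Reactants: 6 syncarpic acid; 7 3-methylbutanal
Product: 8 2-(3-methylbutylidene)-4,4,6,6-tetramethylcyclohexane-1,3,5-trione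
Conditions: piperidine (5 mol%), 4 Å MS, CH2Cl2, 0 °C; short silica pad, used at once
Reagents that add atoms: none
Why: Knoevenagel condensation of the strongly acidic cyclic trione with the aliphatic aldehyde through the iminium ion; the alkylidene carbon has two identical acyl neighbours, so no alkene isomers arise, and the product is used fresh because it can tautomerise and self-add.

Step 6
Reactants: 8 2-(3-methylbutylidene)-4,4,6,6-tetramethylcyclohexane-1,3,5-trione; 7 3-methylbutanal
Product: 9 lactol (3S,4S)-2-hydroxy-6,6,8,8-tetramethyl-4-(2-methylpropyl)-3-(propan-2-yl)-3,4-dihydro-2H-chromene-5,7(6H,8H)-dione (anomer mixture)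
Conditions: (R)-2-[diphenyl(trimethylsilyloxy)methyl]pyrrolidine (10 mol%), 4-nitrobenzoic acid (10 mol%), toluene, 0 °C; then wet silica gel
Reagents that add atoms: none
Why: Enamine-catalysed inverse-electron-demand oxa-Diels–Alder reaction (a Michael addition whose zwitterion closes at once through the ring A enolate oxygen), in which the anti-enamine of 7, shielded on one face by the diphenyl(silyloxy)methyl group of the (R)-catalyst, adds through an endo-type synclinal arrangement to the s-cis-locked oxadiene of 8; the catalyst sets C-3 (S) and the syn-addition topology sets C-4 (S, 3,4-trans), in the same sense as aldehyde additions to nitroalkenes and alkylidene malonates, and the catalyst-bound cyclic N,O-aminal then exchanges its amine for hydroxyl at C-2 (acid co-catalyst, then wet silica gel), which returns the catalyst and gives the lactol.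

Step 7
Reactants: 9 lactol (3S,4S)-2-hydroxy-6,6,8,8-tetramethyl-4-(2-methylpropyl)-3-(propan-2-yl)-3,4-dihydro-2H-chromene-5,7(6H,8H)-dione; 5 methyl 2,2,4,4-tetramethyl-3,5-dioxohexanoate
Product: 11 methyl (8S,9S)-7-hydroxy-9-(2-hydroxy-3,3,5,5-tetramethyl-4,6-dioxocyclohex-1-en-1-yl)-2,2,4,4,11-pentamethyl-3,5-dioxo-8-(propan-2-yl)dodecanoate (both C-7 epimers), via open-chain aldehyde 10 (not isolated)
Conditions: 5, LiN(iPr)2, THF, −78 °C; then 9 pre-treated with LiN(SiMe3)2 (1.0 equiv), THF, −78 °C; AcOH, −78 °C
Reagents that add atoms: none
Why: Aldol addition: the lithium lactolate of 9 opens to aldehyde 10 (held as its lithium trione enolate) because the ring A trione enolate is an excellent leaving group, and the kinetic lithium enolate of 5 (only the methyl group can enolise) should add to the aldehyde at −78 °C faster than it deprotonates the hindered α-position or closes onto its own ester; the C-7 carbinol configuration is irrelevant because step 8 erases it.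

Step 8
Reactants: 11 methyl (8S,9S)-7-hydroxy-9-(2-hydroxy-3,3,5,5-tetramethyl-4,6-dioxocyclohex-1-en-1-yl)-2,2,4,4,11-pentamethyl-3,5-dioxo-8-(propan-2-yl)dodecanoate
Product: 14 ericifolione, via hydroxy bis-trione 12 (not isolated), via alkylidene trione 13 (not isolated)
Conditions: LiN(iPr)2 (3.5 equiv), THF, −78 → 23 °C; then CF3CO2H (excess), 0 → 23 °C, same flask
Reagents that add atoms: none
Why: Excess base removes the ring A enol proton, the C-7 hydroxyl proton and then the only acidic C–H left (the C-6 methylene); the resulting β-oxido enolate, which can neither β-eliminate nor cleave by retro-aldol, attacks the methyl ester in a Dieckmann condensation (6-exo-trig, helped by the gem-dimethyl groups) to form the bond between C-1′ and the enol carbon C-2′ of ring C, and loss of methoxide with deprotonation to the trione enolate makes the closure irreversible (any O-acylated enol lactone is reopened by LiOMe and funnelled to the same enolate). The closest known reaction type is the Dieckmann closure of δ-keto esters to cyclohexane-1,3-diones (step 4), here run on the dianion of a β-hydroxy ketone as in the alkylation chemistry of β-oxido enolates. On acidification carbinol 12 should lose water, as in the second half of a Knoevenagel condensation, to give alkylidene trione 13, which is trapped by the ring A enol oxygen in a 6-exo-trig oxa-Michael addition that closes ring B. C-2 is the only new stereocentre and is set under thermodynamic control, because the oxa-Michael addition is reversible through 13: with the C-4 isobutyl group pseudo-axial (away from the C-5 carbonyl) and the trans C-3 isopropyl group therefore axial, ring C should take the equatorial position cis to isopropyl, which is the (2R) configuration. The step needs C-3 to survive, and the substrate secures this by having no enone or carbonyl next to C-3 during the basic phase, so that an alkylidene appears only in the final acidic, intramolecular event; C-3 and C-4 from step 6 are not touched.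

## Compound list

1 | 2,2,4,4-tetramethylcyclobutane-1,3-dione | CC1(C)C(=O)C(C)(C)C1=O | starting material
2 | methyl 2,2,4-trimethyl-3-oxopentanoate | COC(=O)C(C)(C)C(=O)C(C)C | intermediate
3 | acetaldehyde | CC=O | starting material
4 | methyl 5-hydroxy-2,2,4,4-tetramethyl-3-oxohexanoate (racemic) | COC(=O)C(C)(C)C(=O)C(C)(C)C(C)O | intermediate
5 | methyl 2,2,4,4-tetramethyl-3,5-dioxohexanoate | COC(=O)C(C)(C)C(=O)C(C)(C)C(C)=O | intermediate
6 | syncarpic acid (5-hydroxy-2,2,6,6-tetramethylcyclohex-4-ene-1,3-dione) | CC1(C)C(=O)C=C(O)C(C)(C)C1=O | intermediate
7 | 3-methylbutanal | CC(C)CC=O | starting material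
8 | 2-(3-methylbutylidene)-4,4,6,6-tetramethylcyclohexane-1,3,5-trione | CC(C)CC=C1C(=O)C(C)(C)C(=O)C(C)(C)C1=O | intermediate
9 | (3S,4S)-2-hydroxy-6,6,8,8-tetramethyl-4-(2-methylpropyl)-3-(propan-2-yl)-3,4-dihydro-2H-chromene-5,7(6H,8H)-dione (lactol, anomer mixture) | CC(C)C[C@@H]1C2=C(OC(O)[C@H]1C(C)C)C(C)(C)C(=O)C(C)(C)C2=O | intermediate
10 | (2S,3S)-3-(2-hydroxy-3,3,5,5-tetramethyl-4,6-dioxocyclohex-1-en-1-yl)-5-methyl-2-(propan-2-yl)hexanal (ring-opened form of 9, not isolated) | CC(C)C[C@H](C1=C(O)C(C)(C)C(=O)C(C)(C)C1=O)[C@H](C(C)C)C=O | intermediate
11 | methyl (8S,9S)-7-hydroxy-9-(2-hydroxy-3,3,5,5-tetramethyl-4,6-dioxocyclohex-1-en-1-yl)-2,2,4,4,11-pentamethyl-3,5-dioxo-8-(propan-2-yl)dodecanoate (C-7 epimers) | CC(C)C[C@H](C1=C(O)C(C)(C)C(=O)C(C)(C)C1=O)[C@H](C(C)C)C(O)CC(=O)C(C)(C)C(=O)C(C)(C)C(=O)OC | intermediate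
12 | hydroxy bis-trione: the (2S,3S)-1-hydroxy-5-methyl-2-(propan-2-yl)hexane chain carrying a 2-hydroxy-3,3,5,5-tetramethyl-4,6-dioxocyclohex-1-en-1-yl ring at C-1 (ring C) and another at C-3 (ring A); C-1 epimers, not isolated | CC(C)C[C@H](C1=C(O)C(C)(C)C(=O)C(C)(C)C1=O)[C@H](C(C)C)C(O)C1=C(O)C(C)(C)C(=O)C(C)(C)C1=O | intermediate
13 | alkylidene trione: 2-[(2R,3S)-3-(2-hydroxy-3,3,5,5-tetramethyl-4,6-dioxocyclohex-1-en-1-yl)-5-methyl-2-(propan-2-yl)hexylidene]-4,4,6,6-tetramethylcyclohexane-1,3,5-trione (same spatial arrangement as 11; not isolated) | CC(C)C[C@H](C1=C(O)C(C)(C)C(=O)C(C)(C)C1=O)[C@H](C(C)C)C=C1C(=O)C(C)(C)C(=O)C(C)(C)C1=O | intermediate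
14 | ericifolione, (2R,3S,4S)-2-(2-hydroxy-3,3,5,5-tetramethyl-4,6-dioxocyclohex-1-en-1-yl)-6,6,8,8-tetramethyl-4-(2-methylpropyl)-3-(propan-2-yl)-3,4-dihydro-2H-chromene-5,7(6H,8H)-dione | CC(C)C[C@@H]1C2=C(O[C@@H](C3=C(O)C(C)(C)C(=O)C(C)(C)C3=O)[C@H]1C(C)C)C(C)(C)C(=O)C(C)(C)C2=O | target

## Step count and risks

Total step count: 8. Longest linear sequence: 8 (steps 1 to 8; keto ester 5 is used twice, once for ring A and once for ring C).

Most likely to fail, in this order:

1. **Step 8.** The trilithium species may aggregate, or the enolate carbon may be too hindered to acylate the neopentyl-type ester, so that the Dieckmann closure stalls; prolonged warming could then lead to elimination toward an enone and loss of configuration at C-3. Fallback: ring C is closed on the small fragment instead of on the full skeleton. The fallback sets out from lactol 9 and syncarpic acid 6 (ring closure of 5 as in step 4). The two are joined by a Knoevenagel condensation at the masked aldehyde (ethylenediammonium diacetate cat., CH2Cl2, 23 °C), which should give alkylidene trione 13 in the flask and, through the same oxa-Michael closure and equilibration, come back to the route at 14. This fallback makes no compound outside the list: none F0.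

2. **Step 6.** The amine catalyst may be held back by reversible aza-Michael addition to 8, or may trigger tautomerisation and self-addition of 8, and facial selectivity on the doubly activated acceptor may be poor. Fallback: a chiral Lewis acid replaces the enamine. It sets out from 8, which is bound in a two-point fashion by Cu(OTf)2 carrying a tert-butyl-bis(oxazoline) ligand (10 mol%, CH2Cl2, −40 °C). The dienophile in the inverse-electron-demand hetero-Diels–Alder reaction is (E)-1-ethoxy-3-methylbut-1-ene F1, obtained from commercial 1,1-diethoxy-3-methylbutane by acid-catalysed loss of ethanol (KHSO4, distillation). The endo addition of the (E)-enol ether should give the 3,4-trans 2-ethoxy acetal F2, the ligand enantiomer being chosen to deliver (3S,4S). Hydrolysis (1 M HCl, THF, 23 °C) comes back to the route at lactol 9.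

3. **Step 7.** Proton transfer may compete with addition (enolisation of the hindered α-branched aldehyde, with erosion at C-3), the lithium enolate of 5 may close onto its own ester before it meets the aldehyde, and the aldolate may revert on work-up. Fallback: the enolate is made reductively and is far less basic. It sets out from 5, which is brominated at its only enolisable position (Br2, MeOH, 0 °C) to methyl 6-bromo-2,2,4,4-tetramethyl-3,5-dioxohexanoate F3. A Reformatsky addition of F3 (activated Zn, THF, 0 → 23 °C) to lactol 9, reacting through its open aldehyde form 10, comes back to the route at 11.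

Further compounds
F0 | step 8 | none | none
F1 | step 6 | (E)-1-ethoxy-3-methylbut-1-ene | CCO/C=C/C(C)C
F2 | step 6 | (3S,4S)-2-ethoxy-6,6,8,8-tetramethyl-4-(2-methylpropyl)-3-(propan-2-yl)-3,4-dihydro-2H-chromene-5,7(6H,8H)-dione | CC(C)C[C@@H]1C2=C(OC(OCC)[C@H]1C(C)C)C(C)(C)C(=O)C(C)(C)C2=O
F3 | step 7 | methyl 6-bromo-2,2,4,4-tetramethyl-3,5-dioxohexanoate | COC(=O)C(C)(C)C(=O)C(C)(C)C(=O)CBr
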